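**Retrosynthetic overview**
1. Numbering: decalin C1–C10 (ring A = C1–C5 and C10, ring B = C5–C10). Chain C11–C19 (C19 = lactone C=O). Methyls C20 (on C17), C21 (on C13), C22 (on C8), C24 (on C4), C25 (on C10). Ester carbon C23 (on C4).
2. C14–C15 is cut last: a decalin-bound terminal alkyne C13≡C14, AlMe3 and 3-methylfuran-2-carbaldehyde are joined in one flask. This makes the C13–C21 and C14–C15 bonds, the E-alkene and the C15 stereocentre.
3. Enabling feature: in the C13(CH3)=C14H alkene, C21 is cis to C15, which is the retron of a syn-methylmetalation. The butenolide ring (O, C16–C19, C20 on C17) is a 3-methylfuran plus one oxygen atom, so C15 can be a flat, non-enolisable aldehyde while the base-labile C16 centre does not yet exist.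
4. C16 is relayed from C15: furan, singlet oxygen, γ-hydroxybutenolide, Felkin–Anh hydride, lactonisation. The butenolide ring is formed last.
5. Rings A and B with C5, C6, C9 and C10 are bought in (+)-larixyl acetate. C8 comes from HAT hydration. C4/C23 come from a 6α-alkoxyl-radical C–H etherification, which gives a temporary five-membered ring C23–O–C6 (formed first, opened before the coupling).

Key step: step 10

Assumption: (+)-larixyl acetate and 3-methylfuran-2-carbaldehyde are taken as catalogue chemicals; the sense of induction of the (S)-ligand in step 10 is inferred by analogy, and the antipodal ligand would be used if it proves opposite.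

**Step 1**
Reactants: 1 (+)-larixyl acetate
Product: 2 exomethylene ketone acetate (9β-(3-oxobutyl) chain)
Conditions: KMnO4, BnEt3NCl, CH2Cl2, 0 °C to rt
Reagents that add atoms: none
Why: Permanganate degradation of a tertiary vinyl carbinol (the reaction type used to cut manool-type side chains to methyl ketones) should cleave the unhindered monosubstituted alkene and decarboxylate the resulting α-hydroxy acid, while the hindered 8-exomethylene group and the acetate survive at low temperature under phase transfer; no stereocentre is formed and C13 is erased.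

**Step 2**
Reactants: 2 exomethylene ketone acetate
Product: 3 hydroxy ketone acetate (8α-OH, 8β-CH3)
Conditions: Co(acac)2 (cat.), PhSiH3, O2 (1 atm), THF, rt
Reagents that add atoms: dioxygen O=O
Why: Mukaiyama hydration (cobalt hydride HAT to the CH2 terminus, O2 capture of the tertiary C8 radical, in situ reduction of the peroxide) is Markovnikov-selective, and O2 should approach from the α face because the β face is blocked by the 1,3-diaxial C25 methyl, giving the equatorial 8α-OH and the axial C22 methyl.

**Step 3**
Reactants: 3 hydroxy ketone acetate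
Product: 4 TES ketone acetate (8α-OSiEt3)
Conditions: Et3SiOTf, 2,6-lutidine, CH2Cl2, −78 to −20 °C
Reagents that add atoms: triethylsilyl triflate CC[Si](CC)(CC)OS(=O)(=O)C(F)(F)F
Why: Silyl triflate silylation buffered by a hindered pyridine is the standard way to cap a tertiary alcohol, and at low temperature it should outrun enol silylation of the methyl ketone and cyclodehydration of the δ-hydroxy ketone.

**Step 4**
Reactants: 4 TES ketone acetate
Product: 5 TES hydroxy ketone (free 6α-OH)
Conditions: K2CO3 (cat.), MeOH, 40 °C
Reagents that add atoms: none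
Why: Base-catalysed methanolysis (transesterification) removes the only ester, since the tertiary TES ether and the ketone are inert to carbonate in methanol.

**Step 5**
Reactants: 5 TES hydroxy ketone
Product: 6 ether ketone (6α,23-epoxide, tetrahydrofuran ring C23–O–C6–C5–C4)
Conditions: PhI(OAc)2, I2, cyclohexane/CH2Cl2, visible light, rt
Reagents that add atoms: none
Why: Suárez hypoiodite reaction (alkoxyl radical, 1,5-hydrogen atom transfer, iodination, SN2 ether closure): the equatorial 6α-oxygen and the equatorial 4α-methyl are peri-related and parallel (both anti to the C5–C10 bond), so only this methyl is within reach through a six-membered transition state while the axial C24 and C25 methyls point to the β face, and this choice between the diastereotopic methyls makes C4 stereogenic with the oxidised carbon C23 on the α face as in the target.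

**Step 6**
Reactants: 6 ether ketone
Product: 7 lactone ketone (23,6α-olide)
Conditions: RuCl3·xH2O (cat.), NaIO4, MeCN/EtOAc/H2O, rt
Reagents that add atoms: sodium periodate [Na+].[O-]I(=O)(=O)=O
Why: RuO4 oxidation of a cyclic ether to the lactone should attack the open C23 methylene rather than the C6 methine, whose only hydrogen is axial between the C24 and C25 methyls, and the ketone and the tertiary silyl ether have no oxidisable position.

**Step 7**
Reactants: 7 lactone ketone
Product: 9 lactone alkyne (C13≡C14 terminal alkyne), via enol phosphate 8 (not isolated)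
Conditions: LiN(iPr)2 (1.1 equiv), THF, −78 °C; ClP(O)(OEt)2, −78 °C to rt; LiN(iPr)2 (2.5 equiv), −78 °C to rt; H2O
Reagents that add atoms: none
Why: Kinetic enolate phosphorylation on the methyl side followed by base-induced elimination is the standard methyl ketone to terminal alkyne protocol, and the lactone carbonyl sits on quaternary C4, so it can be neither enolised nor easily attacked by the hindered amide.

**Step 8**
Reactants: 9 lactone alkyne
Product: 11 hydroxy ester alkyne (C23 methyl ester, free 6α-OH), via potassium carboxylate 10 (not isolated)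
Conditions: KOH, EtOH/H2O, reflux; CO2 (s) to pH 8–9, concentrate; MeI, DMF, rt
Reagents that add atoms: potassium hydroxide [K+].[OH-]; iodomethane CI
Why: Saponification of the peri-fused γ-lactone by acyl–oxygen cleavage (C6 untouched) followed by SN2 O-alkylation of the carboxylate never liberates the free acid, which avoids relactonisation, and any loss of the 8-O-TES group would be repaired in step 9.

**Step 9**
Reactants: 11 hydroxy ester alkyne
Product: 12 bis-TES ester alkyne
Conditions: Et3SiOTf (excess), 2,6-lutidine, CH2Cl2, 0 °C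
Reagents that add atoms: triethylsilyl triflate CC[Si](CC)(CC)OS(=O)(=O)C(F)(F)F
Why: Silyl triflate silylation caps the hindered equatorial 6α-OH, which would otherwise become an aluminium alkoxide next to the C23 ester in step 10 and close the lactone again.

**Step 10**
Reactants: 12 bis-TES ester alkyne; 13 3-methylfuran-2-carbaldehyde
Product: 15 furyl carbinol (13E,15S), via alkenylalane 14 (not isolated)
Conditions: AlMe3 (4 equiv), Cp2ZrCl2 (0.3 equiv), CH2Cl2, 0 °C to rt; volatiles removed in vacuo, hexane extraction; Ti(OiPr)4 (excess), (S)-H8-BINOL (10 mol %), THF/toluene, 0 °C, slow addition of 13 (1.5 equiv); aq. potassium sodium tartrate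
Reagents that add atoms: trimethylaluminium C[Al](C)C
Why: Proposed new method: Cp2ZrCl2-catalysed syn-methylalumination of the terminal alkyne places CH3 (C21) on C13 and AlMe2 on C14 (14), and after removal of free AlMe3 the alkenyl group is passed to a tetravalent titanium H8-BINOLate that binds aldehyde 13 and delivers C14 to its Si face, so that two C–C bonds, the E-alkene and C15 arise in one flask. The closest known reaction types are the Negishi carboalumination/aldehyde trapping sequence and the titanium–BINOLate-catalysed enantioselective addition of alkenyl- and arylaluminium reagents to carbonyl compounds, and their merger on a 2,2-disubstituted alkenyl(dimethyl)alane and a furfural is the new element. No ring is closed. The alkene geometry follows from syn-addition and retention during transfer, and C15 (S) is set by the ligand alone because the nearest decalin stereocentre (C9) is five bonds away, the (S)-ligand being chosen by analogy with the Si-face delivery of related alkyl and aryl transfers. The step needs terminal regioselectivity (secured by the unbranched C11–C12 tether), alkenyl over methyl transfer (the sp2 carbon migrates faster and 13 is in excess), suppression of the uncatalysed addition (THF-complexed alane, excess Ti(OiPr)4, slow addition of 13) and inertness of the C23 ester (shielded by quaternary C4 and the 6α-OTES group). Aldehyde 13 has neither an α-hydrogen nor a stereocentre, so enolisation and epimerisation cannot compete.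

**Step 11**
Reactants: 15 furyl carbinol
Product: 16 furyl TBS ether
Conditions: tBuMe2SiCl, imidazole, DMAP (cat.), DMF, rt
Reagents that add atoms: tert-butyldimethylsilyl chloride CC(C)(C)[Si](C)(C)Cl
Why: Imidazole-promoted silylation is non-acidic and therefore protects the ionisation-prone furyl allyl carbinol without allylic transposition, and it installs the bulky non-chelating group needed for step 13.

**Step 12**
Reactants: 16 furyl TBS ether
Product: 18 hydroxybutenolide (C16 hemiketal epimers), via endoperoxide 17 (not isolated)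
Conditions: O2, tetraphenylporphyrin (cat.), visible light, iPr2NEt, CH2Cl2, −78 °C
Reagents that add atoms: dioxygen O=O
Why: Sensitised [4+2] photooxygenation of the electron-rich 2,3-dialkylfuran is followed by Kornblum–DeLaMare fragmentation of 17, whose only removable hydrogen sits on C19, so C19 becomes the lactone carbonyl and C16 the hemiketal carbon; the furan should react with singlet oxygen far faster than the hindered C13=C14 alkene, and the C16 epimer mixture is of no consequence.

**Step 13**
Reactants: 18 hydroxybutenolide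
Product: 20 silylated butenolide (15S,16S), via hydroxy acid 19 (not isolated)
Conditions: NaBH4, CeCl3·7H2O, MeOH/THF, −40 to 0 °C; 1 M HCl to pH 3, rt
Reagents that add atoms: none
Why: Luche-type 1,2-reduction of the ring-opened (Z)-γ-keto acid tautomer under Felkin–Anh control places the bulky non-chelating 15-OTBS group anti to the incoming hydride, which passes the C15 hydrogen and should give the 15,16-syn (threo) relationship, that is 16S, after which acidification closes the butenolide by 5-exo-trig lactonisation of 19.

**Step 14**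
Reactants: 20 silylated butenolide
Product: 21 target CNP0104474.1
Conditions: HF·pyridine, pyridine, THF, 0 °C to rt
Reagents that add atoms: none
Why: Fluoride-driven desilylation in a buffered, weakly acidic medium should remove all three silyl ethers without the basic conditions that would epimerise C16, translactonise the butenolide or close the 6,23-lactone.

**Compound list**
1 | (+)-larixyl acetate: trans-decalin, 4,4-dimethyl, 10β-methyl, 5α-H, 6α-OAc, 8-exomethylene, 9β-[(3S)-3-hydroxy-3-methylpent-4-enyl] | CC1(C)CCC[C@@]2(C)[C@H]1[C@@H](OC(C)=O)CC(=C)[C@@H]2CC[C@](C)(O)C=C | starting material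
2 | exomethylene ketone acetate: as 1 with a 9β-(3-oxobutyl) chain | CC1(C)CCC[C@@]2(C)[C@H]1[C@@H](OC(C)=O)CC(=C)[C@@H]2CCC(C)=O | intermediate
3 | hydroxy ketone acetate: 8α-OH, 8β-methyl | CC1(C)CCC[C@@]2(C)[C@H]1[C@@H](OC(C)=O)C[C@@](C)(O)[C@@H]2CCC(C)=O | intermediate
4 | TES ketone acetate: 8α-OSiEt3, 6α-OAc | CC1(C)CCC[C@@]2(C)[C@H]1[C@@H](OC(C)=O)C[C@@](C)(O[Si](CC)(CC)CC)[C@@H]2CCC(C)=O | intermediate
5 | TES hydroxy ketone: 8α-OSiEt3, 6α-OH | CC1(C)CCC[C@@]2(C)[C@H]1[C@@H](O)C[C@@](C)(O[Si](CC)(CC)CC)[C@@H]2CCC(C)=O | intermediate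
6 | ether ketone: 6α,23-epoxide (4α-CH2–O–C6), 4β-methyl | O3C[C@]1(C)CCC[C@@]2(C)[C@H]1[C@@H]3C[C@@](C)(O[Si](CC)(CC)CC)[C@@H]2CCC(C)=O | intermediate
7 | lactone ketone: 23,6α-olide | O=C3[C@]1(C)CCC[C@@]2(C)[C@H]1[C@@H](O3)C[C@@](C)(O[Si](CC)(CC)CC)[C@@H]2CCC(C)=O | intermediate
8 | enol phosphate: terminal enol diethyl phosphate of 7 | O=C3[C@]1(C)CCC[C@@]2(C)[C@H]1[C@@H](O3)C[C@@](C)(O[Si](CC)(CC)CC)[C@@H]2CCC(=C)OP(=O)(OCC)OCC | intermediate
9 | lactone alkyne: 9β-(but-3-ynyl) chain | O=C3[C@]1(C)CCC[C@@]2(C)[C@H]1[C@@H](O3)C[C@@](C)(O[Si](CC)(CC)CC)[C@@H]2CCC#C | intermediate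
10 | potassium carboxylate: 4α-CO2K, 6α-OH | [K+].[O-]C(=O)[C@]1(C)CCC[C@@]2(C)[C@H]1[C@@H](O)C[C@@](C)(O[Si](CC)(CC)CC)[C@@H]2CCC#C | intermediate
11 | hydroxy ester alkyne: 4α-CO2Me, 6α-OH, 8α-OSiEt3 | COC(=O)[C@]1(C)CCC[C@@]2(C)[C@H]1[C@@H](O)C[C@@](C)(O[Si](CC)(CC)CC)[C@@H]2CCC#C | intermediate
12 | bis-TES ester alkyne: 4α-CO2Me, 6α,8α-bis(OSiEt3) | COC(=O)[C@]1(C)CCC[C@@]2(C)[C@H]1[C@@H](O[Si](CC)(CC)CC)C[C@@](C)(O[Si](CC)(CC)CC)[C@@H]2CCC#C | intermediate
13 | 3-methylfuran-2-carbaldehyde | Cc1ccoc1C=O | starting material
14 | alkenylalane: (E)-C13(CH3)=C14H–AlMe2 | COC(=O)[C@]1(C)CCC[C@@]2(C)[C@H]1[C@@H](O[Si](CC)(CC)CC)C[C@@](C)(O[Si](CC)(CC)CC)[C@@H]2CC/C(C)=C/[Al](C)C | intermediate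
15 | furyl carbinol: (13E,15S)-allylic alcohol bearing 3-methylfuran-2-yl on C15 | COC(=O)[C@]1(C)CCC[C@@]2(C)[C@H]1[C@@H](O[Si](CC)(CC)CC)C[C@@](C)(O[Si](CC)(CC)CC)[C@@H]2CC/C(C)=C/[C@H](O)c1occc1C | intermediate
16 | furyl TBS ether: 15-OSiMe2tBu | COC(=O)[C@]1(C)CCC[C@@]2(C)[C@H]1[C@@H](O[Si](CC)(CC)CC)C[C@@](C)(O[Si](CC)(CC)CC)[C@@H]2CC/C(C)=C/[C@H](O[Si](C)(C)C(C)(C)C)c1occc1C | intermediate
17 | endoperoxide: 2,3,7-trioxabicyclo[2.2.1]hept-5-ene across C16 and C19 | COC(=O)[C@]1(C)CCC[C@@]2(C)[C@H]1[C@@H](O[Si](CC)(CC)CC)C[C@@](C)(O[Si](CC)(CC)CC)[C@@H]2CC/C(C)=C/[C@H](O[Si](C)(C)C(C)(C)C)C12OOC(O1)C=C2C | intermediate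
18 | hydroxybutenolide: 16-hydroxy (both C16 epimers), C19 lactone carbonyl | COC(=O)[C@]1(C)CCC[C@@]2(C)[C@H]1[C@@H](O[Si](CC)(CC)CC)C[C@@](C)(O[Si](CC)(CC)CC)[C@@H]2CC/C(C)=C/[C@H](O[Si](C)(C)C(C)(C)C)C1(O)OC(=O)C=C1C | intermediate
19 | hydroxy acid: (15S,16S,17Z)-16-hydroxy-19-oic acid | COC(=O)[C@]1(C)CCC[C@@]2(C)[C@H]1[C@@H](O[Si](CC)(CC)CC)C[C@@](C)(O[Si](CC)(CC)CC)[C@@H]2CC/C(C)=C/[C@H](O[Si](C)(C)C(C)(C)C)[C@@H](O)/C(C)=C\C(O)=O | intermediate
20 | silylated butenolide: target with 6-O-TES, 8-O-TES, 15-O-TBS | COC(=O)[C@]1(C)CCC[C@@]2(C)[C@H]1[C@@H](O[Si](CC)(CC)CC)C[C@@](C)(O[Si](CC)(CC)CC)[C@@H]2CC/C(C)=C/[C@H](O[Si](C)(C)C(C)(C)C)[C@H]1OC(=O)C=C1C | intermediate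
21 | CNP0104474.1 | COC(=O)[C@]1(C)CCC[C@@]2(C)[C@H]1[C@@H](O)C[C@@](C)(O)[C@@H]2CC/C(C)=C/[C@H](O)[C@H]1OC(=O)C=C1C | target

**Total step count:** 14. **Longest linear sequence:** 14 steps (from 1; 13 is bought).

**Steps most likely to fail**

Step 10.
- Risk: uncatalysed alkenyl transfer directly from aluminium may erode the face selectivity at C15. Methyl transfer may consume the aldehyde. The Lewis acidic carboalumination medium may strip a silyl ether.
- Fallback: it sets out from 12. The Negishi carboalumination is quenched with I2 to give the (E)-alkenyl iodide F1, which is isolated. F1 is coupled with 13 in a catalytic asymmetric Nozaki–Hiyama–Kishi reaction (CrCl2, chiral oxazoline sulfonamide ligand, NiCl2·(2,9-dimethyl-1,10-phenanthroline), Mn, Cp2ZrCl2, LiCl, MeCN, rt). This is a neutral process based on divalent chromium and zerovalent nickel that tolerates esters and silyl ethers and has no aluminium background reaction. It comes back to the route at 15.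

Step 13.
- Risk: hydride delivery to the ring-opened keto acid may show poor facial selectivity. Conjugate reduction or a 1,2-silyl shift from O15 to O16 may intervene before lactonisation.
- Fallback: it sets out from 18 and replaces substrate control by catalyst control on a fixed open-chain substrate. Carboxylate alkylation (MeI, K2CO3, DMF) gives the (Z)-γ-keto methyl ester F2. Corey–Bakshi–Shibata reduction follows (2-methyl-CBS-oxazaborolidine, catecholborane, toluene, −78 °C); both antipodes are available and the one that reinforces the Felkin–Anh bias is kept. This gives the (16S)-γ-hydroxy ester F3, whose alkoxide lactonises at once with loss of methanol, which also outruns silyl migration. It comes back to the route at 20.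

Step 5.
- Risk: β-fragmentation of the 6α-alkoxyl radical (cleavage of C5–C6 to a tertiary radical) may compete with the 1,5-hydrogen atom transfer.
- Fallback: it sets out from 5 and avoids oxygen radicals altogether. Silylation with Et2SiHCl/Et3N gives the diethylhydrosilyl ether F4. Rhodium-catalysed intramolecular δ-C–H silylation of the near methyl group ([Rh(cod)Cl]2, Xantphos, norbornene, THF, 100 °C) closes the six-membered oxasilinane F5. Tamao–Fleming oxidation (H2O2, KHCO3, THF/MeOH) gives the 6α,23-diol F6. Oxidative lactonisation (TEMPO, PhI(OAc)2, CH2Cl2), selective for the primary alcohol, comes back to the route at 7.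

**Further compounds**
F1 | step 10 | (E)-alkenyl iodide (C14–I) of the bis-TES ester | COC(=O)[C@]1(C)CCC[C@@]2(C)[C@H]1[C@@H](O[Si](CC)(CC)CC)C[C@@](C)(O[Si](CC)(CC)CC)[C@@H]2CC/C(C)=C/I
F2 | step 13 | (15S,17Z)-16-oxo-19-oic acid methyl ester | COC(=O)[C@]1(C)CCC[C@@]2(C)[C@H]1[C@@H](O[Si](CC)(CC)CC)C[C@@](C)(O[Si](CC)(CC)CC)[C@@H]2CC/C(C)=C/[C@H](O[Si](C)(C)C(C)(C)C)C(=O)/C(C)=C\C(=O)OC
F3 | step 13 | (15S,16S,17Z)-16-hydroxy-19-oic acid methyl ester | COC(=O)[C@]1(C)CCC[C@@]2(C)[C@H]1[C@@H](O[Si](CC)(CC)CC)C[C@@](C)(O[Si](CC)(CC)CC)[C@@H]2CC/C(C)=C/[C@H](O[Si](C)(C)C(C)(C)C)[C@@H](O)/C(C)=C\C(=O)OC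
F4 | step 5 | 6α-O-diethylhydrosilyl ether of 5 | CC1(C)CCC[C@@]2(C)[C@H]1[C@@H](O[SiH](CC)CC)C[C@@](C)(O[Si](CC)(CC)CC)[C@@H]2CCC(C)=O
F5 | step 5 | oxasilinane (ring O–SiEt2–C23–C4–C5–C6) | O3[Si](CC)(CC)C[C@]1(C)CCC[C@@]2(C)[C@H]1[C@@H]3C[C@@](C)(O[Si](CC)(CC)CC)[C@@H]2CCC(C)=O
F6 | step 5 | 6α,23-diol | OC[C@]1(C)CCC[C@@]2(C)[C@H]1[C@@H](O)C[C@@](C)(O[Si](CC)(CC)CC)[C@@H]2CCC(C)=O
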